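Working numbering (spiro[5.5]undecane): ring A = C1–C6 (C1 carries the vinylic methyl, C4 = CHBr, C5 = CMe2, C6 = spiro carbon); ring B = C6–C11 (C8 = CHCl, C9 = C(CH3)Br).
Enabling feature: the neopentyl bromide carbon C4 of ring A lies two bonds from C2, and C2 is alpha to C1, which can be carried as a ketone. A C2 radical next to that ketone can add to a vinyl group (C3=C4) held on C5, and the C4 radical so formed takes the bromine.
Cuts, last bond first: C1–CH3 (enol triflate coupling); C2–C3 together with C4–Br (atom-transfer radical cyclization of a bromomethyl ketone on C6); C1–C2 (diazomethane); C9–Br, then C8–Cl/C9–O (lactone opening, chlorolactonization); C9–CH3; C5–C6 (Ireland–Claisen of a prenyl ester).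
Forward: ring B is bought as a ketal-protected 4-oxocyclohexanecarboxylic acid; C5–C6 and the vinyl group are installed on the still symmetric ring; ring B is then desymmetrized, methylated and halogenated; ring A closes third from last, at C2–C3.
Stereochemistry: C6 by enantioselective deprotonation of the prochiral ring B ketone with a chiral lithium amide; C8 and C9 from C6 through the carboxyl tether (anti chlorolactonization, then bromide opening of the lactone with retention via the chloronium ion); C4 in the bromine transfer to the ring A radical, biased by the ring A chair.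

Key step: step 10

Remark on conformation: in every intermediate with the quaternary carbon, ring B is assumed to be the chair with the tert-alkyl substituent (later C5) equatorial and the carbonyl-bearing substituent (later C1) axial; the arguments of steps 4, 7, 8 and 10 rest on this.
Remark on the sense of induction: the (R,R)-amide of step 4 is chosen by analogy with 4-tert-butylcyclohexanone, whose (S)-enol derivative maps onto the required (R)-triflate; if the axial ester reverses the sense, the (S,S)-amide is used.

Step 1
Reactants: 1 1,4-dioxaspiro[4.5]decane-8-carboxylic acid; 2 3-methylbut-2-en-1-ol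
Product: 3 3-methylbut-2-en-1-yl 1,4-dioxaspiro[4.5]decane-8-carboxylate
Conditions: DCC, DMAP (cat.), CH2Cl2, 0 °C to rt
Reagents that add atoms: none
Why: Steglich esterification, in which the carbodiimide activates the acid and DMAP transfers the acyl group to the primary allylic alcohol without touching the ketal; no stereocenter is involved.

Step 2
Reactants: 3 3-methylbut-2-en-1-yl 1,4-dioxaspiro[4.5]decane-8-carboxylate
Product: 7 1-(2-methylbut-3-en-2-yl)-4-oxocyclohexane-1-carboxylic acid, via silyl ketene acetal 4 (not isolated), via trimethylsilyl ester 5 (not isolated), via ketal acid 6 (not isolated)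
Conditions: LiN(iPr)2, Me3SiCl, THF, −78 °C to 65 °C; then 2 M HCl, THF, rt
Reagents that add atoms: water, O
Why: Ireland–Claisen rearrangement, in which the ester enolate is trapped as the silyl ketene acetal, a chair [3,3]-sigmatropic shift joins the ring carbon (future C6) to the dimethyl-substituted allyl terminus (future C5) and leaves the vinyl group, and the acidic work-up cleaves silyl ester and dioxolane; the ring is still symmetric, so no stereocenter arises.

Step 3
Reactants: 7 1-(2-methylbut-3-en-2-yl)-4-oxocyclohexane-1-carboxylic acid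
Product: 8 methyl 1-(2-methylbut-3-en-2-yl)-4-oxocyclohexane-1-carboxylate
Conditions: MeI, K2CO3, DMF, rt
Reagents that add atoms: iodomethane, CI
Why: SN2 alkylation of the carboxylate at oxygen avoids acyl substitution at this doubly neopentyl carbonyl group and masks the acid for the enolate chemistry that follows.

Step 4
Reactants: 8 methyl 1-(2-methylbut-3-en-2-yl)-4-oxocyclohexane-1-carboxylate
Product: 10 methyl (1R)-1-(2-methylbut-3-en-2-yl)-4-{[(trifluoromethyl)sulfonyl]oxy}cyclohex-3-ene-1-carboxylate, via lithium enolate 9 (not isolated)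
Conditions: (R,R)-bis(1-phenylethyl)amine, n-BuLi, LiCl, THF, −78 °C; add 8 at −100 °C; then N-(5-chloropyridin-2-yl)triflimide (5-Cl-PyNTf2), −78 °C to rt; aq. NH4Cl
Reagents that add atoms: N-(5-chloropyridin-2-yl)-1,1,1-trifluoro-N-[(trifluoromethyl)sulfonyl]methanesulfonamide, O=S(=O)(N(c1ccc(Cl)cn1)S(=O)(=O)C(F)(F)F)C(F)(F)F
Why: Enantioselective deprotonation of a prochiral 4,4-disubstituted cyclohexanone by a C2-symmetric chiral lithium amide, followed by O-sulfonylation of the enolate: the tert-alkyl group locks the chair with the ester axial, the amide removes one of the two enantiotopic axial α-hydrogens, and the position of the enol double bond thereby makes the quaternary carbon (future C6) a stereocenter of R configuration.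

Step 5
Reactants: 10 methyl (1R)-1-(2-methylbut-3-en-2-yl)-4-{[(trifluoromethyl)sulfonyl]oxy}cyclohex-3-ene-1-carboxylate
Product: 11 methyl (1R)-4-methyl-1-(2-methylbut-3-en-2-yl)cyclohex-3-ene-1-carboxylate
Conditions: MeZnCl, Pd(PPh3)4 (5 mol %), THF, 0 °C to rt
Reagents that add atoms: methylzinc chloride, C[Zn]Cl
Why: Negishi coupling, in which zerovalent palladium inserts into the alkenyl C–O bond of the triflate, methyl is transferred from zinc and reductive elimination gives the trisubstituted ring B alkene carrying the future C9 methyl group; the hindered ester and the vinyl group are inert.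

Step 6
Reactants: 11 methyl (1R)-4-methyl-1-(2-methylbut-3-en-2-yl)cyclohex-3-ene-1-carboxylate
Product: 12 (1R)-4-methyl-1-(2-methylbut-3-en-2-yl)cyclohex-3-ene-1-carboxylic acid
Conditions: NaSEt, DMF, 90 °C; then 1 M HCl
Reagents that add atoms: none
Why: The thiolate attacks the methyl carbon (SN2 dealkylation), which frees the carboxylic acid where hydroxide attack at the shielded carbonyl carbon would fail; the stereocenter is untouched.

Step 7
Reactants: 12 (1R)-4-methyl-1-(2-methylbut-3-en-2-yl)cyclohex-3-ene-1-carboxylic acid
Product: 13 (1S,4R,6S)-6-chloro-1-methyl-4-(2-methylbut-3-en-2-yl)-2-oxabicyclo[2.2.2]octan-3-one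
Conditions: NCS, DABCO (10 mol %), CH2Cl2, −20 °C to 0 °C
Reagents that add atoms: N-chlorosuccinimide, O=C1CCC(=O)N1Cl
Why: Chlorolactonization, in which the chlorenium donor attacks the trisubstituted ring alkene (far more nucleophilic than the neopentyl-flanked vinyl group) and the axial carboxyl group on C6 captures the tertiary end (future C9) in Markovnikov fashion to give the bridged δ-lactone, so that oxygen lands on C9 on the face of the carboxyl carbon and chlorine on C8 anti to it, on the face of the tert-alkyl group; C6 thus fixes both new stereocenters.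

Step 8
Reactants: 13 (1S,4R,6S)-6-chloro-1-methyl-4-(2-methylbut-3-en-2-yl)-2-oxabicyclo[2.2.2]octan-3-one
Product: 14 (1R,3S,4S)-4-bromo-3-chloro-4-methyl-1-(2-methylbut-3-en-2-yl)cyclohexane-1-carboxylic acid
Conditions: HBr (33 % in AcOH), CH2Cl2, 0 °C, dark, BHT (cat.)
Reagents that add atoms: hydrogen bromide, Br
Why: Acid-mediated alkyl–oxygen cleavage of a tertiary bridged lactone (the bond type that HBr cleaves in 1,8-cineole): in the bicyclo[2.2.2] frame the C8–Cl bond is antiperiplanar to the C9–O bond, so ionization regenerates the chloronium ion of step 7 and bromide opens it at the tertiary carbon anti to chlorine, which puts bromine where the lactone oxygen was (retention at C9) and gives the trans bromochloride.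

Step 9
Reactants: 14 (1R,3S,4S)-4-bromo-3-chloro-4-methyl-1-(2-methylbut-3-en-2-yl)cyclohexane-1-carboxylic acid
Product: 17 2-bromo-1-[(1R,3S,4S)-4-bromo-3-chloro-4-methyl-1-(2-methylbut-3-en-2-yl)cyclohexyl]ethan-1-one, via acid chloride 15 (not isolated), via diazoketone 16 (not isolated)
Conditions: (COCl)2, DMF (cat.), CH2Cl2, 0 °C to rt, evaporate; CH2N2 (excess), Et2O, 0 °C to rt; then 48 % aq. HBr, 0 °C
Reagents that add atoms: diazomethane, C=[N+]=[N-]; hydrogen bromide, Br
Why: Acyl chloride formation, acylation of diazomethane (first stage of the Arndt–Eistert sequence, which works for neopentyl acid chlorides) and protonation of the diazoketone with loss of dinitrogen and capture of bromide give the bromomethyl ketone, while the ring halides, the vinyl group and all stereocenters stay as they are.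

Step 10
Reactants: 17 2-bromo-1-[(1R,3S,4S)-4-bromo-3-chloro-4-methyl-1-(2-methylbut-3-en-2-yl)cyclohexyl]ethan-1-one
Product: 18 (4R,6R,8S,9S)-4,9-dibromo-8-chloro-5,5,9-trimethylspiro[5.5]undecan-1-one
Conditions: CuBr (15 mol %), tris(2-pyridylmethyl)amine (15 mol %), AIBN (10 mol %), degassed ClCH2CH2Cl (0.02 M), 60 °C
Reagents that add atoms: none
Why: CuBr with tris(2-pyridylmethyl)amine abstracts bromine reversibly from the α-bromoketone, the electrophilic α-keto radical at C2 adds to the terminal vinyl carbon C3, and the divalent copper bromide complex hands bromine to the resulting secondary C4 radical while returning to monovalent copper; this is the copper-catalysed atom-transfer radical cyclization known for α-halo carbonyl compounds, here in its 6-endo α-halo ketone form. Ring A closes 6-endo-trig because the carbonyl carbon sits inside the forming ring, which strains the 5-exo transition state, and because the internal alkene carbon is flanked by the quaternary C5. C4 is set in the bromine transfer, not in the C–C bond formation: in the ring A chair the C1 carbonyl is expected to lie syn to C7, next to the chlorine-polarized axial hydrogen on C8, so that C7 is equatorial and C11 axial on ring A, and the bulky copper bromide complex should deliver bromine equatorially, away from the syn-axial C11 and therefore cis to C7 as the target requires. This facial bias is modest, so the C4 epimer is the by-product to expect and to remove by chromatography. The step also needs the catalyst to activate the α-keto C–Br bond and not the tertiary C9–Br bond, which the carbonyl activation of the former, the low catalyst loading and the mild temperature should secure; the isomerization is redox-neutral, so the ketone, C8–Cl and C9–Br persist.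

Step 11
Reactants: 18 (4R,6R,8S,9S)-4,9-dibromo-8-chloro-5,5,9-trimethylspiro[5.5]undecan-1-one
Product: 20 (4R,6R,8S,9S)-4,9-dibromo-8-chloro-5,5,9-trimethylspiro[5.5]undec-1-en-1-yl trifluoromethanesulfonate, via potassium enolate 19 (not isolated)
Conditions: KN(SiMe3)2, THF, −78 °C; then 5-Cl-PyNTf2, −78 to −40 °C; aq. NH4Cl
Reagents that add atoms: N-(5-chloropyridin-2-yl)-1,1,1-trifluoro-N-[(trifluoromethyl)sulfonyl]methanesulfonamide, O=S(=O)(N(c1ccc(Cl)cn1)S(=O)(=O)C(F)(F)F)C(F)(F)F
Why: Kinetic enolization can occur only at C2 because C6 is quaternary, and O-sulfonylation of the potassium enolate at −78 °C gives the enol triflate before the enolate can displace the neopentyl C4 bromide or the base can eliminate the ring B halides.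

Step 12
Reactants: 20 (4R,6R,8S,9S)-4,9-dibromo-8-chloro-5,5,9-trimethylspiro[5.5]undec-1-en-1-yl trifluoromethanesulfonate
Product: 21 (4R,6S,8S,9S)-4,9-dibromo-8-chloro-1,5,5,9-tetramethylspiro[5.5]undec-1-ene
Conditions: MeZnCl, Pd(PPh3)4 (5 mol %), THF, 0 °C to rt
Reagents that add atoms: methylzinc chloride, C[Zn]Cl
Why: Negishi coupling, in which zerovalent palladium inserts into the alkenyl triflate far faster than into unactivated secondary or tertiary alkyl halides and the mild methylzinc reagent neither displaces nor eliminates the three C–halogen bonds, so the C1 methyl group and the C1=C2 alkene are set without touching any stereocenter.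

Compound list
1 | 1,4-dioxaspiro[4.5]decane-8-carboxylic acid | OC(=O)C1CCC2(CC1)OCCO2 | starting material
2 | 3-methylbut-2-en-1-ol | CC(C)=CCO | starting material
3 | 3-methylbut-2-en-1-yl 1,4-dioxaspiro[4.5]decane-8-carboxylate | CC(C)=CCOC(=O)C1CCC2(CC1)OCCO2 | intermediate
4 | trimethyl{[(3-methylbut-2-en-1-yl)oxy](1,4-dioxaspiro[4.5]decan-8-ylidene)methoxy}silane (silyl ketene acetal) | CC(C)=CCOC(O[Si](C)(C)C)=C1CCC2(CC1)OCCO2 | intermediate (not isolated)
5 | trimethylsilyl 8-(2-methylbut-3-en-2-yl)-1,4-dioxaspiro[4.5]decane-8-carboxylate | C=CC(C)(C)C1(CCC2(CC1)OCCO2)C(=O)O[Si](C)(C)C | intermediate (not isolated)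
6 | 8-(2-methylbut-3-en-2-yl)-1,4-dioxaspiro[4.5]decane-8-carboxylic acid | C=CC(C)(C)C1(CCC2(CC1)OCCO2)C(=O)O | intermediate (not isolated)
7 | 1-(2-methylbut-3-en-2-yl)-4-oxocyclohexane-1-carboxylic acid | C=CC(C)(C)C1(CCC(=O)CC1)C(=O)O | intermediate
8 | methyl 1-(2-methylbut-3-en-2-yl)-4-oxocyclohexane-1-carboxylate | COC(=O)C1(CCC(=O)CC1)C(C)(C)C=C | intermediate
9 | lithium (4R)-4-(methoxycarbonyl)-4-(2-methylbut-3-en-2-yl)cyclohex-1-en-1-olate | COC(=O)[C@]1(C(C)(C)C=C)CCC(O[Li])=CC1 | intermediate (not isolated)
10 | methyl (1R)-1-(2-methylbut-3-en-2-yl)-4-{[(trifluoromethyl)sulfonyl]oxy}cyclohex-3-ene-1-carboxylate | COC(=O)[C@]1(C(C)(C)C=C)CCC(OS(=O)(=O)C(F)(F)F)=CC1 | intermediate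
11 | methyl (1R)-4-methyl-1-(2-methylbut-3-en-2-yl)cyclohex-3-ene-1-carboxylate | COC(=O)[C@]1(C(C)(C)C=C)CCC(C)=CC1 | intermediate
12 | (1R)-4-methyl-1-(2-methylbut-3-en-2-yl)cyclohex-3-ene-1-carboxylic acid | OC(=O)[C@]1(C(C)(C)C=C)CCC(C)=CC1 | intermediate
13 | (1S,4R,6S)-6-chloro-1-methyl-4-(2-methylbut-3-en-2-yl)-2-oxabicyclo[2.2.2]octan-3-one | O=C1O[C@@]2(C)CC[C@]1(C(C)(C)C=C)C[C@@H]2Cl | intermediate
14 | (1R,3S,4S)-4-bromo-3-chloro-4-methyl-1-(2-methylbut-3-en-2-yl)cyclohexane-1-carboxylic acid | OC(=O)[C@]1(C(C)(C)C=C)CC[C@](C)(Br)[C@@H](Cl)C1 | intermediate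
15 | (1R,3S,4S)-4-bromo-3-chloro-4-methyl-1-(2-methylbut-3-en-2-yl)cyclohexane-1-carbonyl chloride | ClC(=O)[C@]1(C(C)(C)C=C)CC[C@](C)(Br)[C@@H](Cl)C1 | intermediate (not isolated)
16 | 2-diazo-1-[(1R,3S,4S)-4-bromo-3-chloro-4-methyl-1-(2-methylbut-3-en-2-yl)cyclohexyl]ethan-1-one | [N-]=[N+]=CC(=O)[C@]1(C(C)(C)C=C)CC[C@](C)(Br)[C@@H](Cl)C1 | intermediate (not isolated)
17 | 2-bromo-1-[(1R,3S,4S)-4-bromo-3-chloro-4-methyl-1-(2-methylbut-3-en-2-yl)cyclohexyl]ethan-1-one | BrCC(=O)[C@]1(C(C)(C)C=C)CC[C@](C)(Br)[C@@H](Cl)C1 | intermediate
18 | (4R,6R,8S,9S)-4,9-dibromo-8-chloro-5,5,9-trimethylspiro[5.5]undecan-1-one | O=C1CC[C@@H](Br)C(C)(C)[C@]12CC[C@](C)(Br)[C@@H](Cl)C2 | intermediate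
19 | potassium (4R,6R,8S,9S)-4,9-dibromo-8-chloro-5,5,9-trimethylspiro[5.5]undec-1-en-1-olate | [K]OC1=CC[C@@H](Br)C(C)(C)[C@]12CC[C@](C)(Br)[C@@H](Cl)C2 | intermediate (not isolated)
20 | (4R,6R,8S,9S)-4,9-dibromo-8-chloro-5,5,9-trimethylspiro[5.5]undec-1-en-1-yl trifluoromethanesulfonate | O=S(=O)(OC1=CC[C@@H](Br)C(C)(C)[C@]12CC[C@](C)(Br)[C@@H](Cl)C2)C(F)(F)F | intermediate
21 | (4R,6S,8S,9S)-4,9-dibromo-8-chloro-1,5,5,9-tetramethylspiro[5.5]undec-1-ene | CC1=CC[C@@H](Br)C(C)(C)[C@]12CC[C@](C)(Br)[C@@H](Cl)C2 | target

Total step count: 12. Longest linear sequence: 12 steps (1 to 21); 2 enters in step 1.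

Steps most likely to fail

Step 10. Bromine may be transferred to the C4 radical with too little facial discrimination, and monovalent copper may abstract bromine from the tertiary C9–Br bond, after which the β-chloro radical sheds chlorine and ring B is lost as an alkene. The fallback sets out from 17 and avoids the metal. Displacement of the primary bromide with KSC(S)OEt (acetone, 0 °C) gives O-ethyl S-(2-oxoalkyl) carbonodithioate F1. Dilauroyl peroxide in refluxing ClCH2CH2Cl then starts a xanthate group-transfer chain that closes ring A in the same 6-endo sense and gives the C4 xanthate F2; either C4 epimer serves, since both return to the same radical. Radical exchange with ethyl 2-bromo-2-methylpropanoate and dilauroyl peroxide in hot chlorobenzene replaces the xanthate by bromine; this bulky tertiary bromo ester favours equatorial delivery, and the chain carriers do not abstract halogen from ring B. The route is rejoined at 18.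

Step 8. The tethered carboxyl group may recapture the chloronium ion faster than bromide does, or reclose on the tertiary bromide during isolation and acid chloride formation; an open tertiary cation could also take bromide on the chlorine face. The fallback sets out from 13 and introduces the ketone carbon before the bromide. MeLi (1.1 equiv, THF, −78 °C, quenched cold with AcOH so that the hemiketal alkoxide cannot open and displace the C8 chlorine) adds once to the lactone and gives methyl lactol F3. HBr in AcOH/CH2Cl2 ionizes the same C9–O bond with the same antiperiplanar chlorine, but the leaving group is now a hemiketal oxygen that departs as a ketone carbonyl and does not return; the product is methyl ketone F4 with the trans bromochloride. KN(SiMe3)2 and Me3SiCl at −78 °C give silyl enol ether F5 (only one side is enolizable), and NBS at 0 °C gives 17, where the route is rejoined.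

Step 4. The amide may discriminate poorly between the two enantiotopic axial α-hydrogens, because the axial ester is 1,3-diaxial to both, and the enolate may equilibrate before it is triflated; either would lower the enantiomeric purity of everything that follows. The fallback sets out from 2 and uses resolution in place of asymmetric deprotonation. Commercial racemic 4-methylcyclohex-3-ene-1-carboxylic acid F6 is esterified with 2 (DCC, DMAP) to prenyl ester F7. Ireland–Claisen rearrangement (LiN(iPr)2, Me3SiCl, THF, −78 to 65 °C) proceeds through silyl ketene acetal F8 and trimethylsilyl ester F9, and aqueous acid gives racemic acid F10. Fractional crystallization with the appropriate 1-phenylethylamine enantiomer should give the salt of the (R)-acid F11 (the amine is chosen so that this salt is the less soluble one), while the salt of the (S)-acid F12 stays in the mother liquor. Acidification of F11 with 1 M HCl returns the route at 12, and steps 2 to 6 are then not needed.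

Further compounds
F1 | step 10 | O-ethyl S-{2-[(1R,3S,4S)-4-bromo-3-chloro-4-methyl-1-(2-methylbut-3-en-2-yl)cyclohexyl]-2-oxoethyl} carbonodithioate | CCOC(=S)SCC(=O)[C@]1(C(C)(C)C=C)CC[C@](C)(Br)[C@@H](Cl)C1
F2 | step 10 | S-[(6R,8S,9S)-9-bromo-8-chloro-5,5,9-trimethyl-1-oxospiro[5.5]undecan-4-yl] O-ethyl carbonodithioate (either C4 epimer) | O=C1CCC(SC(=S)OCC)C(C)(C)[C@]12CC[C@](C)(Br)[C@@H](Cl)C2
F3 | step 8 | (1S,4R,6S)-6-chloro-1,3-dimethyl-4-(2-methylbut-3-en-2-yl)-2-oxabicyclo[2.2.2]octan-3-ol (either C3 epimer) | CC1(O)O[C@@]2(C)CC[C@]1(C(C)(C)C=C)C[C@@H]2Cl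
F4 | step 8 | 1-[(1R,3S,4S)-4-bromo-3-chloro-4-methyl-1-(2-methylbut-3-en-2-yl)cyclohexyl]ethan-1-one | CC(=O)[C@]1(C(C)(C)C=C)CC[C@](C)(Br)[C@@H](Cl)C1
F5 | step 8 | ({1-[(1R,3S,4S)-4-bromo-3-chloro-4-methyl-1-(2-methylbut-3-en-2-yl)cyclohexyl]ethenyl}oxy)trimethylsilane | C=C(O[Si](C)(C)C)[C@]1(C(C)(C)C=C)CC[C@](C)(Br)[C@@H](Cl)C1
F6 | step 4 | racemic 4-methylcyclohex-3-ene-1-carboxylic acid | CC1=CCC(CC1)C(=O)O
F7 | step 4 | 3-methylbut-2-en-1-yl 4-methylcyclohex-3-ene-1-carboxylate (racemic) | CC1=CCC(CC1)C(=O)OCC=C(C)C
F8 | step 4 | trimethyl{[(3-methylbut-2-en-1-yl)oxy](4-methylcyclohex-3-en-1-ylidene)methoxy}silane | CC1=CCC(CC1)=C(OCC=C(C)C)O[Si](C)(C)C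
F9 | step 4 | trimethylsilyl 4-methyl-1-(2-methylbut-3-en-2-yl)cyclohex-3-ene-1-carboxylate (racemic) | CC1=CCC(CC1)(C(C)(C)C=C)C(=O)O[Si](C)(C)C
F10 | step 4 | racemic 4-methyl-1-(2-methylbut-3-en-2-yl)cyclohex-3-ene-1-carboxylic acid | CC1=CCC(CC1)(C(C)(C)C=C)C(=O)O
F11 | step 4 | 1-phenylethylammonium (1R)-4-methyl-1-(2-methylbut-3-en-2-yl)cyclohex-3-ene-1-carboxylate (one amine enantiomer; the SMILES of F11 and F12 omit the configuration of its stereocenter) | CC([NH3+])c1ccccc1.[O-]C(=O)[C@]1(C(C)(C)C=C)CCC(C)=CC1
F12 | step 4 | 1-phenylethylammonium (1S)-4-methyl-1-(2-methylbut-3-en-2-yl)cyclohex-3-ene-1-carboxylate | CC([NH3+])c1ccccc1.[O-]C(=O)[C@@]1(C(C)(C)C=C)CCC(C)=CC1
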